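**Two amounts.** At 40.0 h the dawn run holds 12.6% of its substrate as target and the winter run 10.7%, with the charge raised from 0.13 M to 1.1 M. These two readings lie furthest apart in charge. Their gap of 1.9 percentage points stands above the scatter of 0.3 points. The same pair at 15.0 h, 1.4% and 1.0%, differs by 0.4 points, close to that scatter. The dusk reading, 11.5%, lies between them.

| flask | substrate | reagent | remark | time |
|---|---|---|---|---|
| dawn | 0.13 M | 1.5 M | run made earlier |  |
| dusk | 0.51 M | 1.5 M | run made earlier |  |
| winter | 1.1 M | 1.5 M | run made earlier |  |
| Sunday's | 0.15 M | 1.50 M |  | 3.0 d |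
| Wednesday's | 0.50 M | 1.50 M |  | 3.0 d |
| Tuesday's | 1.5 M | 1.50 M |  | 3.0 d |

| dawn: time / h | dawn: target / % | dusk: time / h | dusk: target / % | winter: time / h | winter: target / % |
|---|---|---|---|---|---|
| 3.00 | 0 | 5.00 | 0.4 | 3.00 | 0 |
| 6.00 | 0 | 12.0 | 0.4 | 6.00 | 0.2 |
| 15.0 | 1.4 | 25.0 | 4.2 | 15.0 | 1.0 |
| 40.0 | 12.6 | 40.0 | 11.5 | 40.0 | 10.7 |

(scatter of a reading: 0.3 percentage points)

- "hardly changes" means that all values lie within two and a half points (for a concentration: within two and a half percent of the largest)

- amount of target at the end, in percent of the substrate charged for Sunday's, Wednesday's, Tuesday's, in this order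
- the course of these numbers from the first flask to the last (falls, then rises / rises, then falls / hardly changes / rises all the way / falls all the way)

**One molecule.** A molecule of substrate follows a road to target, and its pace shows in percentages that stay close across the charges. The fall with charge means that a molecule's chance of having reached target by 40.0 h shrinks as the charge grows. The ratio of the two amounts is the share kept, 84.9%. Spread over the rise in charge, the share lost is 0.155 M⁻¹. This share of target lost per unit of charge is the charge loss.

**Own reckoning.** Take the charge loss as linear in charge and as holding at 3.0 d. Wednesday's then ends at 94.6% of Sunday's target percentage, and Tuesday's at 79.0%. The row falls.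

**The forecast.** The forecast gave 40%, 36% and 29%, falls all the way, and called the decline “consistent with reagent depletion”. Its Tuesday's stands at 72.5% of its Sunday's, lower than the 79.0% reckoned here.

**The flask.** The flask gives 37.8%, 34.7% and 28.1%: falls all the way.

    intermediate A ⇌ intermediate B (K = 2.50, k = 0.312 h⁻¹)
    intermediate C → target (k = 0.0370 h⁻¹)
    substrate → intermediate A (k = 0.0270 h⁻¹)
    reagent + intermediate B → intermediate C (k = 0.0333 M⁻¹ h⁻¹)
    2 substrate → self-condensation product (k = 0.00723 M⁻¹ h⁻¹)

Wednesday's stands at 91.8% of Sunday's, against 94.6% from the charge loss, and Tuesday's at 74.3%, against 79.0%; the row itself gives a charge loss of 0.190 M⁻¹, beside the 0.155 M⁻¹ read earlier. At the start of Sunday's, substrate goes to intermediate A 12 times as fast as to self-condensation product, a selectivity factor. At 3.00 d, Tuesday's holds 26.3% of its substrate charge as self-condensation product and keeps 57.3% of its reagent charge, and Sunday's holds 3.74% and keeps 94.0%.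

The earlier runs and the new flask are calculated for an exercise, noise included.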